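**Plan**

- Labels: chroman 1 = O1, C2, C3, C4 with benzo ring A (pyran = ring C) and ring B on C3; ring E = arene on C4 (E1 on C4, E2 OMe, E4 OH, E6 on C3'); chroman 2 = O1', C2', C3', C4' (pyran = ring D) with benzo ring F.
- Retrosynthetic cuts, in order: the five O-benzyl groups; ring C at O1–C2 and C3–C4 (ring A ortho-quinone methide with C4 as methide carbon + ring B arylacetaldehyde); ring D at O1'–C2'; E6–C3' and E1–C4 in one cut (aryne + beta-ketoester); C3'–C4' (Knoevenagel condensation/conjugate reduction).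
- Enabling feature: E1 and E6 are neighbouring ring E carbons carrying the two carbon arms (C4 and C3'), with the E2 methoxy group next to E1. They are the two carbons of a 3-methoxy-5-(benzyloxy)benzyne, and the methoxy group decides which arm goes where.
- Forward: the aryne precursor (from vanillin) and the alpha-benzylated beta-ketoester are joined on ring E; ring D is then closed by Mitsunobu etherification and ring C by an enamine-catalysed quinone methide annulation; lactol reduction and hydrogenolysis finish.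
- Stereochemistry: C3' (R) from a Ru-catalysed dynamic kinetic resolution hydrogenation of the alpha-aryl aldehyde; C3 (R) and C4 (S), trans, from the chiral secondary amine in the ring C annulation. The two controls are independent.

Key step: step 12

Assumption: 2,3-dihydroxy-4-methoxybenzaldehyde (30) is a catalogue compound; the sense of induction of both chiral catalysts is inferred by analogy with simple 2-arylalkanals and propanal, and the mirror-image catalyst would be used if the first batch shows the opposite sense.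
Abbreviations: DMM-SDP = 7,7'-bis[bis(4-methoxy-3,5-dimethylphenyl)phosphino]-1,1'-spirobiindane; DACH = trans-cyclohexane-1,2-diamine; MOM = methoxymethyl.

**Route**

Step 1
Reactants: 1 vanillin
Product: 2 4-formyl-2-methoxyphenyl isopropylcarbamate
Conditions: iPrNCO, Et3N (cat.), CH2Cl2, rt
Reagents that add atoms: isopropyl isocyanate, CC(C)N=C=O
Why: Base-catalysed addition of the phenol to the isocyanate (O-carbamoylation) masks the phenol and installs the group that later directs ortho-lithiation.

Step 2
Reactants: 2 4-formyl-2-methoxyphenyl isopropylcarbamate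
Product: 4 4-hydroxy-2-methoxyphenyl isopropylcarbamate, via aryl formate 3 (not isolated)
Conditions: mCPBA, CH2Cl2, rt; then Et3N (cat.), MeOH, rt
Reagents that add atoms: mCPBA, O=C(OO)c1cccc(Cl)c1
Why: Baeyer–Villiger (Dakin-type) oxidation in which the oxygenated aryl group migrates, followed by methanolysis of the labile formate while the carbamate stays in place.

Step 3
Reactants: 4 4-hydroxy-2-methoxyphenyl isopropylcarbamate
Product: 5 4-(benzyloxy)-2-methoxyphenyl isopropylcarbamate
Conditions: BnBr, K2CO3, DMF, rt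
Reagents that add atoms: benzyl bromide, BrCc1ccccc1
Why: Williamson etherification of the only free phenol; the carbamate N–H is much less acidic and is not alkylated.

Step 4
Reactants: 5 4-(benzyloxy)-2-methoxyphenyl isopropylcarbamate
Product: 8 4-(benzyloxy)-2-methoxy-6-(trimethylsilyl)phenyl isopropylcarbamate, via N-silyl carbamate 6 (not isolated), via N-silyl C-silyl carbamate 7 (not isolated)
Conditions: TBSOTf, TMEDA, Et2O, 0 °C to rt; n-BuLi, TMEDA, −78 °C; TMSCl, −78 °C to rt; aq. NaHSO4
Reagents that add atoms: chlorotrimethylsilane, C[Si](C)(C)Cl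
Why: Carbamate-directed ortho-metalation after in situ N-silylation lithiates the only free position ortho to the carbamate, TMSCl traps the aryllithium, and the N–Si bond is hydrolysed on work-up.

Step 5
Reactants: 8 4-(benzyloxy)-2-methoxy-6-(trimethylsilyl)phenyl isopropylcarbamate
Product: 10 4-(benzyloxy)-2-methoxy-6-(trimethylsilyl)phenyl triflate, via silylphenol 9 (not isolated)
Conditions: DBU, Et2NH, MeCN, 40 °C; then PhNTf2, rt
Reagents that add atoms: N-phenylbis(trifluoromethanesulfonimide), O=S(=O)(N(c1ccccc1)S(=O)(=O)C(F)(F)F)C(F)(F)F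
Why: E1cB cleavage of the N–H carbamate (isocyanate trapped by Et2NH) frees the phenoxide, which is O-sulfonylated in the same flask.

Step 6
Reactants: 11 2,4-dihydroxyacetophenone
Product: 12 1-[4-(benzyloxy)-2-hydroxyphenyl]ethanone
Conditions: BnBr, K2CO3, acetone, reflux
Reagents that add atoms: benzyl bromide, BrCc1ccccc1
Why: Williamson etherification is selective for the 4-OH because the 2-OH is held in a hydrogen bond to the ketone.

Step 7
Reactants: 12 1-[4-(benzyloxy)-2-hydroxyphenyl]ethanone
Product: 13 1-[4-(benzyloxy)-2-(methoxymethoxy)phenyl]ethanone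
Conditions: MOMCl, iPr2NEt, CH2Cl2, 0 °C to reflux
Reagents that add atoms: chloromethyl methyl ether, COCCl
Why: O-alkylation (MOM protection) gives an acetal that survives base, fluoride and hydride and can later be removed without touching benzyl ethers.

Step 8
Reactants: 13 1-[4-(benzyloxy)-2-(methoxymethoxy)phenyl]ethanone
Product: 14 methyl 3-[4-(benzyloxy)-2-(methoxymethoxy)phenyl]-3-oxopropanoate
Conditions: NaH, (MeO)2CO, toluene, reflux; then AcOH
Reagents that add atoms: dimethyl carbonate, COC(=O)OC
Why: Crossed Claisen condensation of the ketone enolate with dimethyl carbonate, driven by deprotonation of the beta-ketoester formed.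

Step 9
Reactants: 15 2,4-dihydroxybenzaldehyde
Product: 16 4-(benzyloxy)-2-hydroxybenzaldehyde
Conditions: BnBr, NaHCO3, KI (cat.), MeCN, reflux
Reagents that add atoms: benzyl bromide, BrCc1ccccc1
Why: Williamson etherification with a weak base alkylates only the more acidic, non-chelated 4-OH.

Step 10
Reactants: 16 4-(benzyloxy)-2-hydroxybenzaldehyde
Product: 17 4-(benzyloxy)-2-(methoxymethoxy)benzaldehyde
Conditions: MOMCl, iPr2NEt, CH2Cl2, 0 °C to rt
Reagents that add atoms: chloromethyl methyl ether, COCCl
Why: O-alkylation (MOM protection) marks the ring F oxygen that must later be freed selectively for closure of ring D.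

Step 11
Reactants: 14 methyl 3-[4-(benzyloxy)-2-(methoxymethoxy)phenyl]-3-oxopropanoate; 17 4-(benzyloxy)-2-(methoxymethoxy)benzaldehyde
Product: 19 alpha-benzyl beta-ketoester (racemic), via benzylidene ketoester 18 (not isolated)
Conditions: piperidine (cat.), AcOH (cat.), toluene, reflux (Dean–Stark); then Hantzsch ester, 80 °C
Reagents that add atoms: none
Why: Knoevenagel condensation followed by conjugate transfer hydrogenation of the alkylidene 1,3-dicarbonyl by the Hantzsch dihydropyridine forms C3'–C4' without touching benzyl ethers or the ketone and avoids an unstable dialkoxybenzyl halide.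

Step 12
Reactants: 19 alpha-benzyl beta-ketoester; 10 4-(benzyloxy)-2-methoxy-6-(trimethylsilyl)phenyl triflate
Product: 22 ring E keto ester (racemic), via aryne 20 (not isolated), via benzocyclobutenoxide 21 (not isolated)
Conditions: CsF (3 equiv), MeCN, 80 °C
Reagents that add atoms: none
Why: Fluoride desilylates 10 with loss of triflate to give aryne 20; the cesium enolate of 19 adds through C3' to E6, the aryne carbon remote from the methoxy group, the aryl anion formed at E1 attacks the ketone carbonyl (4-exo-trig) to give benzocyclobutenoxide 21, and cleavage of the C3'–C4 bond of that strained ring leaves an ester enolate that is protonated to 22. The closest known reaction type is the acyl-alkylation of arynes by insertion into the alpha-carbon–carbonyl bond of beta-ketoesters, which also covers alpha-substituted (cyclic) substrates. No ring is retained, since the four-membered ring is only a transient. C3' is created without control by protonation of a planar enolate and is corrected in step 16. The step needs regioselectivity, which the E2 methoxy group secures because a 3-alkoxyaryne takes up nucleophiles at the carbon meta to oxygen so that the carbanion develops next to it. It also needs attack on the ketone instead of the ester, which the higher electrophilicity of the ketone should secure.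

Step 13
Reactants: 22 ring E keto ester
Product: 23 ring E keto acid (racemic)
Conditions: LiOH, THF/MeOH/H2O, 50 °C; then 1 M HCl
Reagents that add atoms: lithium hydroxide, [Li+].[OH-]
Why: Saponification gives the free acid, the one oxidation level at which the ester carbon can be reduced without reducing the diaryl ketone.

Step 14
Reactants: 23 ring E keto acid
Product: 24 keto alcohol (racemic)
Conditions: BH3·THF, THF, 0 °C to rt; then MeOH
Reagents that add atoms: none
Why: Chemoselective borane reduction proceeds through an acyloxyborane and is much faster for the acid than for the hindered, donor-substituted diaryl ketone.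

Step 15
Reactants: 24 keto alcohol
Product: 25 keto aldehyde (racemic)
Conditions: Dess–Martin periodinane, NaHCO3, CH2Cl2, 0 °C to rt
Reagents that add atoms: none
Why: Dess–Martin oxidation under buffered conditions gives the configurationally labile alpha-aryl aldehyde without exposing it to the acid that would cyclise it onto the neighbouring ketone.

Step 16
Reactants: 25 keto aldehyde
Product: 26 (R)-keto alcohol
Conditions: H2 (50 atm), RuCl2[(R)-DMM-SDP][(S,S)-DACH] (0.5 mol %), KOtBu (20 mol %), iPrOH/toluene, rt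
Reagents that add atoms: none
Why: Asymmetric hydrogenation under dynamic kinetic resolution: KOtBu racemises the alpha-aryl aldehyde through its enolate faster than it is reduced, the chiral diphosphine/diamine ruthenium hydride reduces one enantiomer preferentially and so sets C3' as R, and the tri-ortho-substituted diaryl ketone is too hindered to compete.

Step 17
Reactants: 26 (R)-keto alcohol
Product: 27 (R)-keto alcohol bisphenol
Conditions: conc. HCl (cat.), MeOH/THF, 50 °C
Reagents that add atoms: none
Why: Acid-catalysed acetal exchange removes both MOM groups at once; benzyl ethers, the ketone and the primary alcohol tolerate dilute methanolic HCl.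

Step 18
Reactants: 27 (R)-keto alcohol bisphenol
Product: 28 (3'R)-isoflavan ketone
Conditions: PPh3, DIAD, THF, 0 °C to rt
Reagents that add atoms: none
Why: Intramolecular Mitsunobu etherification closes ring D (6-exo-tet, ring F phenol onto the activated primary carbon) without touching C3'; the ketone-chelated ring A phenol could only form a nine-membered ring and should not compete.

Step 19
Reactants: 28 (3'R)-isoflavan ketone
Product: 29 ortho-hydroxybenzhydrol (both carbinol epimers)
Conditions: LiAlH4, THF, −10 to 0 °C; then aq. potassium sodium tartrate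
Reagents that add atoms: none
Why: Hydride reduction of the diaryl ketone; the new carbinol configuration is irrelevant because it is erased in step 22, and the cold, non-acidic work-up avoids premature ionisation.

Step 20
Reactants: 30 2,3-dihydroxy-4-methoxybenzaldehyde
Product: 31 2,3-bis(benzyloxy)-4-methoxybenzaldehyde
Conditions: BnBr, K2CO3, DMF, 60 °C
Reagents that add atoms: benzyl bromide, BrCc1ccccc1
Why: Twofold Williamson etherification protects the catechol as benzyl ethers that are removed together with the others at the end.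

Step 21
Reactants: 31 2,3-bis(benzyloxy)-4-methoxybenzaldehyde
Product: 33 [2,3-bis(benzyloxy)-4-methoxyphenyl]acetaldehyde, via enol ether 32 (not isolated)
Conditions: MeOCH2PPh3Cl, KOtBu, THF, 0 °C to rt; then 2 M HCl, THF, 50 °C
Reagents that add atoms: (methoxymethyl)triphenylphosphonium chloride, COC[P+](c1ccccc1)(c1ccccc1)c1ccccc1.[Cl-]; water, O
Why: Wittig methoxymethylenation and hydrolysis of the enol ether give the one-carbon homologated aldehyde; the alkene geometry is of no consequence because it is lost on hydrolysis.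

Step 22
Reactants: 29 ortho-hydroxybenzhydrol; 33 [2,3-bis(benzyloxy)-4-methoxyphenyl]acetaldehyde
Product: 35 (3R,4S)-chroman-2-ol (lactol), via ortho-quinone methide 34 (not isolated)
Conditions: (R)-2-[diphenyl(trimethylsilyloxy)methyl]pyrrolidine (20 mol %), PhCO2H (20 mol %), CHCl3, rt
Reagents that add atoms: none
Why: Enamine-catalysed Michael addition/hemiacetalisation (formal [4+2]) onto the ortho-quinone methide released from the doubly donor-stabilised benzhydrol by the weak acid: the (E)-enamine reacts on the face away from the diphenyl(silyloxy)methyl group, which sets C3 as R, and the synclinal approach to the (E)-quinone methide places ring B and ring E trans, which sets C4 as S, before the phenol closes ring C (6-exo-trig onto the iminium carbon).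

Step 23
Reactants: 35 (3R,4S)-chroman-2-ol
Product: 36 penta-O-benzyl target
Conditions: Et3SiH, CF3CO2H, CH2Cl2, −20 to 0 °C
Reagents that add atoms: none
Why: Ionic hydrogenation: acid ionises the lactol to the cyclic oxocarbenium ion, which the silane reduces to the C2 methylene without touching C3 or C4.

Step 24
Reactants: 36 penta-O-benzyl target
Product: 37 CNP0227211.1
Conditions: H2 (1 atm), 10 % Pd/C, EtOAc/MeOH, rt
Reagents that add atoms: none
Why: Hydrogenolysis cleaves the five benzyl aryl ethers, while both chroman C–O bonds are alkyl aryl ethers and no stereocentre bears a leaving group, so the skeleton and the three stereocentres are retained.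

**Compound list**

1 | vanillin (4-hydroxy-3-methoxybenzaldehyde) | COc1cc(C=O)ccc1O | starting material
2 | 4-formyl-2-methoxyphenyl propan-2-ylcarbamate | COc1cc(C=O)ccc1OC(=O)NC(C)C | intermediate
3 | 4-(formyloxy)-2-methoxyphenyl propan-2-ylcarbamate (aryl formate, formed in the flask) | COc1cc(OC=O)ccc1OC(=O)NC(C)C | intermediate
4 | 4-hydroxy-2-methoxyphenyl propan-2-ylcarbamate | COc1cc(O)ccc1OC(=O)NC(C)C | intermediate
5 | 4-(benzyloxy)-2-methoxyphenyl propan-2-ylcarbamate | COc1cc(OCc2ccccc2)ccc1OC(=O)NC(C)C | intermediate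
6 | 4-(benzyloxy)-2-methoxyphenyl [tert-butyl(dimethyl)silyl](propan-2-yl)carbamate (formed in the flask) | COc1cc(OCc2ccccc2)ccc1OC(=O)N(C(C)C)[Si](C)(C)C(C)(C)C | intermediate
7 | 4-(benzyloxy)-2-methoxy-6-(trimethylsilyl)phenyl [tert-butyl(dimethyl)silyl](propan-2-yl)carbamate (formed in the flask) | COc1cc(OCc2ccccc2)cc([Si](C)(C)C)c1OC(=O)N(C(C)C)[Si](C)(C)C(C)(C)C | intermediate
8 | 4-(benzyloxy)-2-methoxy-6-(trimethylsilyl)phenyl propan-2-ylcarbamate | COc1cc(OCc2ccccc2)cc([Si](C)(C)C)c1OC(=O)NC(C)C | intermediate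
9 | 4-(benzyloxy)-2-methoxy-6-(trimethylsilyl)phenol (formed in the flask as its DBU salt) | COc1cc(OCc2ccccc2)cc([Si](C)(C)C)c1O | intermediate
10 | 4-(benzyloxy)-2-methoxy-6-(trimethylsilyl)phenyl trifluoromethanesulfonate | COc1cc(OCc2ccccc2)cc([Si](C)(C)C)c1OS(=O)(=O)C(F)(F)F | intermediate
11 | 2,4-dihydroxyacetophenone | CC(=O)c1ccc(O)cc1O | starting material
12 | 1-[4-(benzyloxy)-2-hydroxyphenyl]ethanone | CC(=O)c1ccc(OCc2ccccc2)cc1O | intermediate
13 | 1-[4-(benzyloxy)-2-(methoxymethoxy)phenyl]ethanone | CC(=O)c1ccc(OCc2ccccc2)cc1OCOC | intermediate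
14 | methyl 3-[4-(benzyloxy)-2-(methoxymethoxy)phenyl]-3-oxopropanoate | COC(=O)CC(=O)c1ccc(OCc2ccccc2)cc1OCOC | intermediate
15 | 2,4-dihydroxybenzaldehyde | O=Cc1ccc(O)cc1O | starting material
16 | 4-(benzyloxy)-2-hydroxybenzaldehyde | O=Cc1ccc(OCc2ccccc2)cc1O | intermediate
17 | 4-(benzyloxy)-2-(methoxymethoxy)benzaldehyde | O=Cc1ccc(OCc2ccccc2)cc1OCOC | intermediate
18 | methyl 2-[4-(benzyloxy)-2-(methoxymethoxy)benzoyl]-3-[4-(benzyloxy)-2-(methoxymethoxy)phenyl]prop-2-enoate (E/Z mixture, formed in the flask) | COC(=O)C(=Cc1ccc(OCc2ccccc2)cc1OCOC)C(=O)c1ccc(OCc2ccccc2)cc1OCOC | intermediate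
19 | methyl 2-[4-(benzyloxy)-2-(methoxymethoxy)benzyl]-3-[4-(benzyloxy)-2-(methoxymethoxy)phenyl]-3-oxopropanoate (racemic) | COC(=O)C(Cc1ccc(OCc2ccccc2)cc1OCOC)C(=O)c1ccc(OCc2ccccc2)cc1OCOC | intermediate
20 | 5-(benzyloxy)-3-methoxybenzyne (1-(benzyloxy)-3-methoxycyclohexa-1,3-dien-5-yne, formed in the flask) | COC1=CC(OCc2ccccc2)=CC#C1 | intermediate
21 | cesium benzocyclobutenoxide: four-membered ring E1–C4(O−)(ring A aryl)–C3'(CO2Me)(CH2-ring F aryl)–E6 fused to ring E (formed in the flask) | COC(=O)C1(Cc2ccc(OCc3ccccc3)cc2OCOC)c2cc(OCc3ccccc3)cc(OC)c2C1([O-])c1ccc(OCc2ccccc2)cc1OCOC.[Cs+] | intermediate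
22 | methyl 2-{5-(benzyloxy)-2-[4-(benzyloxy)-2-(methoxymethoxy)benzoyl]-3-methoxyphenyl}-3-[4-(benzyloxy)-2-(methoxymethoxy)phenyl]propanoate (racemic) | COC(=O)C(Cc1ccc(OCc2ccccc2)cc1OCOC)c1cc(OCc2ccccc2)cc(OC)c1C(=O)c1ccc(OCc2ccccc2)cc1OCOC | intermediate
23 | 2-{5-(benzyloxy)-2-[4-(benzyloxy)-2-(methoxymethoxy)benzoyl]-3-methoxyphenyl}-3-[4-(benzyloxy)-2-(methoxymethoxy)phenyl]propanoic acid (racemic) | OC(=O)C(Cc1ccc(OCc2ccccc2)cc1OCOC)c1cc(OCc2ccccc2)cc(OC)c1C(=O)c1ccc(OCc2ccccc2)cc1OCOC | intermediate
24 | {4-(benzyloxy)-2-[1-[4-(benzyloxy)-2-(methoxymethoxy)phenyl]-3-hydroxypropan-2-yl]-6-methoxyphenyl}[4-(benzyloxy)-2-(methoxymethoxy)phenyl]methanone (racemic) | OCC(Cc1ccc(OCc2ccccc2)cc1OCOC)c1cc(OCc2ccccc2)cc(OC)c1C(=O)c1ccc(OCc2ccccc2)cc1OCOC | intermediate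
25 | 2-{5-(benzyloxy)-2-[4-(benzyloxy)-2-(methoxymethoxy)benzoyl]-3-methoxyphenyl}-3-[4-(benzyloxy)-2-(methoxymethoxy)phenyl]propanal (racemic) | O=CC(Cc1ccc(OCc2ccccc2)cc1OCOC)c1cc(OCc2ccccc2)cc(OC)c1C(=O)c1ccc(OCc2ccccc2)cc1OCOC | intermediate
26 | {4-(benzyloxy)-2-[(2R)-1-[4-(benzyloxy)-2-(methoxymethoxy)phenyl]-3-hydroxypropan-2-yl]-6-methoxyphenyl}[4-(benzyloxy)-2-(methoxymethoxy)phenyl]methanone | OC[C@H](Cc1ccc(OCc2ccccc2)cc1OCOC)c1cc(OCc2ccccc2)cc(OC)c1C(=O)c1ccc(OCc2ccccc2)cc1OCOC | intermediate
27 | {4-(benzyloxy)-2-[(2R)-1-[4-(benzyloxy)-2-hydroxyphenyl]-3-hydroxypropan-2-yl]-6-methoxyphenyl}[4-(benzyloxy)-2-hydroxyphenyl]methanone | OC[C@H](Cc1ccc(OCc2ccccc2)cc1O)c1cc(OCc2ccccc2)cc(OC)c1C(=O)c1ccc(OCc2ccccc2)cc1O | intermediate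
28 | {4-(benzyloxy)-2-[(3R)-7-(benzyloxy)-3,4-dihydro-2H-chromen-3-yl]-6-methoxyphenyl}[4-(benzyloxy)-2-hydroxyphenyl]methanone | O=C(c1ccc(OCc2ccccc2)cc1O)c1c(OC)cc(OCc2ccccc2)cc1[C@@H]1COc2cc(OCc3ccccc3)ccc2C1 | intermediate
29 | 5-(benzyloxy)-2-[{4-(benzyloxy)-2-[(3R)-7-(benzyloxy)-3,4-dihydro-2H-chromen-3-yl]-6-methoxyphenyl}(hydroxy)methyl]phenol (both carbinol epimers) | OC(c1ccc(OCc2ccccc2)cc1O)c1c(OC)cc(OCc2ccccc2)cc1[C@@H]1COc2cc(OCc3ccccc3)ccc2C1 | intermediate
30 | 2,3-dihydroxy-4-methoxybenzaldehyde | COc1ccc(C=O)c(O)c1O | starting material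
31 | 2,3-bis(benzyloxy)-4-methoxybenzaldehyde | COc1ccc(C=O)c(OCc2ccccc2)c1OCc1ccccc1 | intermediate
32 | 2,3-bis(benzyloxy)-1-methoxy-4-(2-methoxyethenyl)benzene (E/Z mixture, formed in the flask) | COC=Cc1ccc(OC)c(OCc2ccccc2)c1OCc1ccccc1 | intermediate
33 | [2,3-bis(benzyloxy)-4-methoxyphenyl]acetaldehyde | O=CCc1ccc(OC)c(OCc2ccccc2)c1OCc1ccccc1 | intermediate
34 | (6E)-3-(benzyloxy)-6-({4-(benzyloxy)-2-[(3R)-7-(benzyloxy)-3,4-dihydro-2H-chromen-3-yl]-6-methoxyphenyl}methylidene)cyclohexa-2,4-dien-1-one (formed in the flask) | O=C1C=C(OCc2ccccc2)C=C/C1=C\c1c(OC)cc(OCc2ccccc2)cc1[C@@H]1COc2cc(OCc3ccccc3)ccc2C1 | intermediate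
35 | (3R,4S)-7-(benzyloxy)-4-{4-(benzyloxy)-2-[(3R)-7-(benzyloxy)-3,4-dihydro-2H-chromen-3-yl]-6-methoxyphenyl}-3-[2,3-bis(benzyloxy)-4-methoxyphenyl]-3,4-dihydro-2H-chromen-2-ol (both C2 epimers) | COc1ccc([C@@H]2C(O)Oc3cc(OCc4ccccc4)ccc3[C@H]2c5c(OC)cc(OCc6ccccc6)cc5[C@@H]7COc8cc(OCc9ccccc9)ccc8C7)c(OCc2ccccc2)c1OCc1ccccc1 | intermediate
36 | (3R,4S)-7-(benzyloxy)-4-{4-(benzyloxy)-2-[(3R)-7-(benzyloxy)-3,4-dihydro-2H-chromen-3-yl]-6-methoxyphenyl}-3-[2,3-bis(benzyloxy)-4-methoxyphenyl]-3,4-dihydro-2H-chromene | COc1ccc([C@@H]2COc3cc(OCc4ccccc4)ccc3[C@H]2c5c(OC)cc(OCc6ccccc6)cc5[C@@H]7COc8cc(OCc9ccccc9)ccc8C7)c(OCc2ccccc2)c1OCc1ccccc1 | intermediate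
37 | CNP0227211.1, (3R,4S)-3-(2,3-dihydroxy-4-methoxyphenyl)-4-{4-hydroxy-2-[(3R)-7-hydroxy-3,4-dihydro-2H-chromen-3-yl]-6-methoxyphenyl}-3,4-dihydro-2H-chromen-7-ol | COc1ccc([C@@H]2COc3cc(O)ccc3[C@H]2c2c(OC)cc(O)cc2[C@@H]2COc3cc(O)ccc3C2)c(O)c1O | target

**Step count and risks**

Total step count: 24. Longest linear sequence: 16 steps (steps 1–5, 12–19, 22–24, from vanillin).

Steps most likely to fail:

Step 12. The tertiary enolate carbon of 19 may add slowly to the aryne. The aryl anion at E1 may also be protonated before it reaches the donor-deactivated ketone (plain alpha-arylation), or it may attack the ester carbonyl instead. The fallback keeps the aryne insertion but moves the C3'–C4' bond formation behind it; it sets out from 14, 10 and 17 and returns at 22. Ketoester 14 and 10 under the same CsF/MeCN conditions (the parent case of the insertion) should give methyl {5-(benzyloxy)-2-[4-(benzyloxy)-2-(methoxymethoxy)benzoyl]-3-methoxyphenyl}acetate F1. Aldehyde 17 is reduced with NaBH4 to [4-(benzyloxy)-2-(methoxymethoxy)phenyl]methanol F2 and converted with CBr4/PPh3 into 4-(benzyloxy)-1-(bromomethyl)-2-(methoxymethoxy)benzene F3, used at once. Deprotonation of F1 with NaH in THF and alkylation with F3 then gives 22.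

Step 16. Racemisation of the bulky aldehyde may be slower than its reduction, the catalyst may discriminate poorly between the two enantiomers, or the ketone may be reduced as well. The fallback replaces catalytic deracemisation by classical resolution at the acid stage; it sets out from 23 and returns at 26, bypassing steps 14–16. Racemic acid 23 and 1-phenylethylamine of the handedness that delivers the (2R)-acid are crystallised from EtOAc/EtOH to give the less soluble salt, 1-phenylethanaminium (2R)-2-{5-(benzyloxy)-2-[4-(benzyloxy)-2-(methoxymethoxy)benzoyl]-3-methoxyphenyl}-3-[4-(benzyloxy)-2-(methoxymethoxy)phenyl]propanoate F4. The amine enantiomer with which the (2R)-salt crystallises first is chosen by trial. Acidification frees the (2R)-acid F5, and BH3·THF reduction as in step 14 gives 26.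

Step 22. The di-ortho-substituted ring E may shield the methide carbon from the bulky enamine, facial selectivity may be poor, or the arylacetaldehyde may self-condense faster than it is trapped. The fallback uses a small preformed nucleophile under Brønsted acid catalysis; it sets out from 29 and 31 and returns at 36. Aldehyde 31 is methoxymethylenated (MeOCH2PPh3Cl, KOtBu) and the (E)-isomer, 2,3-bis(benzyloxy)-1-methoxy-4-[(E)-2-methoxyethenyl]benzene F6, is isolated by chromatography. Benzhydrol 29 and F6 with a chiral BINOL-derived phosphoric acid (TRIP, 10 mol %, toluene, −20 °C; catalyst enantiomer chosen for the 3R,4S adduct) should undergo the inverse-electron-demand hetero-Diels–Alder reaction of quinone methide 34 and give the 3,4-trans 2-methoxychroman F7. Et3SiH/BF3·OEt2 in CH2Cl2 at −78 °C removes the acetal methoxy group and gives 36. If catalyst control is weak, the two C3/C4 diastereomers (C3' being fixed) are separated at 36 by preparative HPLC.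

**Further compounds**

F1 | step 12 | methyl {5-(benzyloxy)-2-[4-(benzyloxy)-2-(methoxymethoxy)benzoyl]-3-methoxyphenyl}acetate | COC(=O)Cc1cc(OCc2ccccc2)cc(OC)c1C(=O)c1ccc(OCc2ccccc2)cc1OCOC
F2 | step 12 | [4-(benzyloxy)-2-(methoxymethoxy)phenyl]methanol | OCc1ccc(OCc2ccccc2)cc1OCOC
F3 | step 12 | 4-(benzyloxy)-1-(bromomethyl)-2-(methoxymethoxy)benzene | BrCc1ccc(OCc2ccccc2)cc1OCOC
F4 | step 16 | 1-phenylethanaminium (2R)-2-{5-(benzyloxy)-2-[4-(benzyloxy)-2-(methoxymethoxy)benzoyl]-3-methoxyphenyl}-3-[4-(benzyloxy)-2-(methoxymethoxy)phenyl]propanoate (one amine enantiomer, its stereocentre left unspecified in the SMILES) | [O-]C(=O)[C@H](Cc1ccc(OCc2ccccc2)cc1OCOC)c1cc(OCc2ccccc2)cc(OC)c1C(=O)c1ccc(OCc2ccccc2)cc1OCOC.CC([NH3+])c1ccccc1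
F5 | step 16 | (2R)-2-{5-(benzyloxy)-2-[4-(benzyloxy)-2-(methoxymethoxy)benzoyl]-3-methoxyphenyl}-3-[4-(benzyloxy)-2-(methoxymethoxy)phenyl]propanoic acid | OC(=O)[C@H](Cc1ccc(OCc2ccccc2)cc1OCOC)c1cc(OCc2ccccc2)cc(OC)c1C(=O)c1ccc(OCc2ccccc2)cc1OCOC
F6 | step 22 | 2,3-bis(benzyloxy)-1-methoxy-4-[(E)-2-methoxyethenyl]benzene | CO/C=C/c1ccc(OC)c(OCc2ccccc2)c1OCc1ccccc1
F7 | step 22 | (3R,4S)-7-(benzyloxy)-4-{4-(benzyloxy)-2-[(3R)-7-(benzyloxy)-3,4-dihydro-2H-chromen-3-yl]-6-methoxyphenyl}-3-[2,3-bis(benzyloxy)-4-methoxyphenyl]-2-methoxy-3,4-dihydro-2H-chromene (C2 epimers) | COc1ccc([C@@H]2C(OC)Oc3cc(OCc4ccccc4)ccc3[C@H]2c5c(OC)cc(OCc6ccccc6)cc5[C@@H]7COc8cc(OCc9ccccc9)ccc8C7)c(OCc2ccccc2)c1OCc1ccccc1
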